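**Retrosynthetic overview**

1. Letters for the six-membered ring: a = ring-fusion CH, b = olefinic C–Me, c = olefinic C carrying the macrocyclic CH2, d = allylic CH(OH), e = CH(OH) next to f, f = quaternary C–Me (a and f are shared with the cyclopentane).
2. Target ⇐ anti-opening by water at d of the β-epoxide 19 ⇐ tricyclic cyclohexa-1,3-diene 18 (b=c–d=e).
3. 18 ⇐ 17 (key step): the tethered terminal alkyne (c≡d) is inserted into the C=C of a cyclobutene (b=e, fused at a–f). The bonds b=c and d=e form, the six- and eleven-membered rings close together, and the four-membered ring is lost.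
4. Enabling feature: b=c–d(OH)–e(OH) is a 1,3-diene in disguise whose inner atoms c and d are an alkyne. Atoms a and f are cis on the cyclopentane, so they can tie b to e in a strained cyclobutene, whose convex face also delivers the all-cis cyclopentane.
5. 17 ⇐ enal 8 (from the enone–allene [2+2] adduct 3) + dialkylzinc from (R)-β-citronellene. Ring order: cyclopentane (bought) → cyclobutane (temporary, step 1) → six- and eleven-membered rings together (step 13) → oxirane (step 14).

Key step: step 13

Assumption: the sense of induction of the chiral catalysts in steps 1 and 14 is assigned by analogy with the parent catalyst systems; if it proves opposite, the antipodal catalyst is used.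

**Route**

Step 1
Reactants: 1 3-methylcyclopent-2-en-1-one; 2 propadiene (allene)
Product: 3 (1S,5R)-5-methyl-7-methylidenebicyclo[3.2.0]heptan-2-one
Conditions: hν (366 nm), chiral prolinol-derived oxazaborolidine·AlBr3 (50 mol%), excess 2, CH2Cl2, −75 °C
Reagents that add atoms: none
Why: Enone–allene [2+2] photocycloaddition under chiral Lewis-acid catalysis (known for cyclic enones with simple olefins); allene should add head-to-head (its central carbon to the enone α-carbon), the cis ring fusion is dictated by the four-membered ring, and the carbonyl-bound Lewis acid shields one enone face and so sets a and f together.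

Step 2
Reactants: 3 (1S,5R)-5-methyl-7-methylidenebicyclo[3.2.0]heptan-2-one
Product: 4 ethyl 2-[(1S,5R)-5-methyl-7-methylidenebicyclo[3.2.0]heptan-2-ylidene]acetate (E/Z mixture)
Conditions: (EtO)2P(O)CH2CO2Et, NaH, THF, 0 → 65 °C
Reagents that add atoms: triethyl phosphonoacetate, CCOC(=O)CP(=O)(OCC)OCC
Why: Horner–Wadsworth–Emmons olefination of the cyclopentanone; no stereocentre is created and the E/Z ratio is irrelevant because both isomers converge in step 3.

Step 3
Reactants: 4 ethyl 2-[(1S,5R)-5-methyl-7-methylidenebicyclo[3.2.0]heptan-2-ylidene]acetate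
Product: 5 ethyl 2-[(1S,2S,5R)-5-methyl-7-methylidenebicyclo[3.2.0]heptan-2-yl]acetate
Conditions: Cu(OAc)2·H2O (5 mol%), 1,2-bis(diphenylphosphino)benzene (5 mol%), PhMe2SiH, PhMe, rt; aqueous work-up
Reagents that add atoms: none
Why: Copper hydride-catalysed 1,4-reduction of the β,β-disubstituted enoate (isolated methylidene untouched); hydride should reach the ring carbon from the convex face, anti to the cyclobutane, placing the acetate arm cis to the four-membered ring whatever the enoate geometry (stereoconvergent).

Step 4
Reactants: 5 ethyl 2-[(1S,2S,5R)-5-methyl-7-methylidenebicyclo[3.2.0]heptan-2-yl]acetate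
Product: 6 ethyl 2-[(1S,2S,5R)-5,7-dimethylbicyclo[3.2.0]hept-6-en-2-yl]acetate
Conditions: Co(salen-tBu,tBu)Cl (3 mol%), PhSiH3 (3 mol%), PhH, rt
Reagents that add atoms: none
Why: Hydrogen-atom-transfer olefin isomerisation (cobalt hydride); the exocyclic 1,1-disubstituted alkene should move into the four-membered ring towards its CH2 group, the only alternative being a far more strained ring-fusion olefin, and no stereocentre is touched.

Step 5
Reactants: 6 ethyl 2-[(1S,2S,5R)-5,7-dimethylbicyclo[3.2.0]hept-6-en-2-yl]acetate
Product: 7 2-[(1S,2S,5R)-5,7-dimethylbicyclo[3.2.0]hept-6-en-2-yl]acetaldehyde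
Conditions: DIBAL-H (1.1 equiv), CH2Cl2, −78 °C; Rochelle salt
Reagents that add atoms: none
Why: Partial reduction of the ester with DIBAL-H at low temperature (stable tetrahedral aluminate), leaving the cyclobutene intact.

Step 6
Reactants: 7 2-[(1S,2S,5R)-5,7-dimethylbicyclo[3.2.0]hept-6-en-2-yl]acetaldehyde
Product: 8 2-[(1S,2R,5R)-5,7-dimethylbicyclo[3.2.0]hept-6-en-2-yl]prop-2-enal
Conditions: aq. HCHO (37%), pyrrolidine (10 mol%), EtCO2H (10 mol%), i-PrOH, 45 °C
Reagents that add atoms: formaldehyde, C=O
Why: Amine-catalysed α-methylenation of the aldehyde (Mannich condensation–elimination) under nearly neutral conditions, which should not move the new double bond into conjugation with the ring CH.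

Step 7
Reactants: 9 (R)-β-citronellene, (3R)-3,7-dimethylocta-1,6-diene
Product: 10 (4R)-4-methylhex-5-enal
Conditions: O3 (1.0 equiv, Sudan III end point), CH2Cl2–MeOH, −78 °C; Me2S
Reagents that add atoms: ozone, [O-][O+]=O
Why: Chemoselective ozonolysis of the electron-rich trisubstituted alkene in the presence of the monosubstituted one, with reductive work-up; the stereocentre comes from the chiral pool.

Step 8
Reactants: 10 (4R)-4-methylhex-5-enal
Product: 11 (5R)-5-methylhept-6-en-1-yne
Conditions: dimethyl (1-diazo-2-oxopropyl)phosphonate, K2CO3, MeOH, 0 °C → rt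
Reagents that add atoms: dimethyl (1-diazo-2-oxopropyl)phosphonate, COP(=O)(OC)C(=[N+]=[N-])C(C)=O
Why: Ohira–Bestmann (Seyferth–Gilbert) homologation of the aldehyde to the terminal alkyne under mild base; the remote stereocentre is not affected.

Step 9
Reactants: 11 (5R)-5-methylhept-6-en-1-yne
Product: 12 trimethyl[(5R)-5-methylhept-6-en-1-yn-1-yl]silane
Conditions: n-BuLi, THF, −78 °C; TMSCl
Reagents that add atoms: chlorotrimethylsilane, C[Si](C)(C)Cl
Why: Deprotonation of the terminal alkyne and C-silylation, which masks the alkyne for the hydroboration and organozinc chemistry of step 10.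

Step 10
Reactants: 12 trimethyl[(5R)-5-methylhept-6-en-1-yn-1-yl]silane; 8 2-[(1S,2R,5R)-5,7-dimethylbicyclo[3.2.0]hept-6-en-2-yl]prop-2-enal
Product: 15 (3S,6R)-2-[(1S,2R,5R)-5,7-dimethylbicyclo[3.2.0]hept-6-en-2-yl]-6-methyl-10-(trimethylsilyl)dec-1-en-9-yn-3-ol, via alkyldiethylborane 13 (not isolated), via dialkylzinc 14 (not isolated)
Conditions: 12, Et2BH (from BH3·SMe2/Et3B), 0 °C → rt; Et2Zn, 0 °C, then volatiles removed in vacuo; Ti(OiPr)4, (1R,2R)-N,N'-bis(trifluoromethanesulfonyl)cyclohexane-1,2-diamine (8 mol%), PhMe, −20 °C, then 8; aq. NH4Cl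
Reagents that add atoms: none
Why: Hydroboration of the terminal alkene, boron–zinc exchange and titanium/bis(sulfonamide)-catalysed enantioselective addition of the dialkylzinc to the enal; the (1R,2R)-ligand should deliver the alkyl group to the aldehyde face that gives the (S)-carbinol by reagent control, overriding the weak bias of the remote ring stereocentres.

Step 11
Reactants: 15 (3S,6R)-2-[(1S,2R,5R)-5,7-dimethylbicyclo[3.2.0]hept-6-en-2-yl]-6-methyl-10-(trimethylsilyl)dec-1-en-9-yn-3-ol
Product: 16 (3S,6R)-2-[(1S,2R,5R)-5,7-dimethylbicyclo[3.2.0]hept-6-en-2-yl]-6-methyldec-1-en-9-yn-3-ol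
Conditions: K2CO3 (cat.), MeOH, rt
Reagents that add atoms: none
Why: Base-catalysed methanolytic C-desilylation of the alkynylsilane, done before acetylation so that no ester is exposed to methoxide.

Step 12
Reactants: 16 (3S,6R)-2-[(1S,2R,5R)-5,7-dimethylbicyclo[3.2.0]hept-6-en-2-yl]-6-methyldec-1-en-9-yn-3-ol
Product: 17 (3S,6R)-2-[(1S,2R,5R)-5,7-dimethylbicyclo[3.2.0]hept-6-en-2-yl]-6-methyldec-1-en-9-yn-3-yl acetate
Conditions: Ac2O, pyridine, DMAP (cat.), CH2Cl2, 0 °C → rt
Reagents that add atoms: acetic anhydride, CC(=O)OC(C)=O
Why: DMAP-catalysed acetylation of the secondary allylic alcohol with retention of configuration.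

Step 13
Reactants: 17 (3S,6R)-2-[(1S,2R,5R)-5,7-dimethylbicyclo[3.2.0]hept-6-en-2-yl]-6-methyldec-1-en-9-yn-3-yl acetate
Product: 18 tricyclic diene acetate (the target skeleton with d and e as a cis CH=CH unit: a cyclohexa-1,3-diene b=c–d=e fused to the cyclopentane and bridged by the eleven-membered ring)
Conditions: Grubbs second-generation catalyst (10 mol%, two portions), PhMe (1 mM, slow addition of 17), 80 °C, Ar
Reagents that add atoms: none
Why: Proposed new method: a ruthenium methylidene should open the strained trisubstituted cyclobutene with Ru ending on the CH terminus e and a transient isopropenyl group on b (ring-opening metathesis); the alkylidene on e should then add across the tethered terminal alkyne with the usual terminal-alkyne regiochemistry (e bonds to the alkyne CH, d) to give the vinylcarbene on c, and ring-closing metathesis of this carbene onto the isopropenyl group should form the tetrasubstituted b=c bond and return the methylidene, so that no atom is lost; the closest known reaction types are the methylene-free ring expansion of cycloalkenes by alkyne insertion (enyne metathesis), ring-opening/ring-closing enyne cascades of strained cycloalkenes, endo-mode macrocyclic enyne ring closure and dienyne cascades that end in tetrasubstituted olefins. Ring closure: d=e forms first in an endo-mode macrocyclic enyne closure (13-membered perimeter), and b=c then closes the six-membered ring by ring-closing metathesis and thereby also completes the eleven-membered ring. No new stereocentre is formed: the five existing ones are carried through, the d=e geometry is fixed as Z by the six-membered ring, and b=c must carry the chain trans to the ring-fusion carbon. The selectivities needed are the ring-opening regiochemistry (secured by the methyl group on b, which keeps Ru off the more substituted terminus), capture of the alkylidene by the alkyne only (closure onto the exocyclic methylene would give a norbornene and closure onto the isopropenyl group would re-form the cyclobutene, both uphill) and intramolecularity (secured by high dilution and slow addition). The alternative order (alkyne first, then ring opening of the cyclobutene by the vinylcarbene on c at b, then six-ring closure of the alkylidene on e) leads to the same diene, so both entry channels converge. Only the (Z)-vinylcarbene can close; the (E) isomer is expected to re-enter by secondary metathesis, and this is the main uncertainty.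

Step 14
Reactants: 18 tricyclic diene acetate
Product: 19 β-epoxide of 18 at the disubstituted d=e double bond (oxirane cis to the angular methyl group)
Conditions: (S,S)-Jacobsen Mn(salen)Cl catalyst (5 mol%), mCPBA, NMO, CH2Cl2, −78 °C
Reagents that add atoms: 3-chloroperoxybenzoic acid, OOC(=O)c1cccc(Cl)c1
Why: Jacobsen–Katsuki epoxidation, which prefers the conjugated cis-disubstituted olefin over the isolated 1,1-disubstituted and the shielded tetrasubstituted double bonds; oxygen should be delivered to the convex face syn to the angular methyl group, the intrinsic bias being reinforced by the (S,S)-catalyst (assigned by analogy with 2,2-dimethylchromene).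

Step 15
Reactants: 19 β-epoxide
Product: 20 target, CNP0192310.1
Conditions: (salen)Co(III)OAc (5 mol%), H2O (3 equiv), THF, 0 °C → rt
Reagents that add atoms: water, O
Why: (salen)Co(III)-catalysed hydrolytic epoxide opening: water should attack the allylic carbon d in SN2 fashion anti to the oxirane oxygen (the neopentyl carbon e is blocked), which inverts d and leaves the oxygen on e in place, giving the trans-diol while the acetate survives the neutral conditions.

**Compound list**

1 | 3-methylcyclopent-2-en-1-one | CC1=CC(=O)CC1 | starting material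
2 | propadiene (allene) | C=C=C | starting material
3 | (1S,5R)-5-methyl-7-methylidenebicyclo[3.2.0]heptan-2-one | C=C1C[C@@]2(C)CCC(=O)[C@@H]12 | intermediate
4 | ethyl 2-[(1S,5R)-5-methyl-7-methylidenebicyclo[3.2.0]heptan-2-ylidene]acetate (E/Z mixture) | C=C1C[C@@]2(C)CCC(=CC(=O)OCC)[C@@H]12 | intermediate
5 | ethyl 2-[(1S,2S,5R)-5-methyl-7-methylidenebicyclo[3.2.0]heptan-2-yl]acetate | C=C1C[C@@]2(C)CC[C@@H](CC(=O)OCC)[C@@H]12 | intermediate
6 | ethyl 2-[(1S,2S,5R)-5,7-dimethylbicyclo[3.2.0]hept-6-en-2-yl]acetate | CC1=C[C@@]2(C)CC[C@@H](CC(=O)OCC)[C@@H]12 | intermediate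
7 | 2-[(1S,2S,5R)-5,7-dimethylbicyclo[3.2.0]hept-6-en-2-yl]acetaldehyde | CC1=C[C@@]2(C)CC[C@@H](CC=O)[C@@H]12 | intermediate
8 | 2-[(1S,2R,5R)-5,7-dimethylbicyclo[3.2.0]hept-6-en-2-yl]prop-2-enal | CC1=C[C@@]2(C)CC[C@@H](C(=C)C=O)[C@@H]12 | intermediate
9 | (R)-β-citronellene, (3R)-3,7-dimethylocta-1,6-diene | C=C[C@H](C)CCC=C(C)C | starting material
10 | (4R)-4-methylhex-5-enal | C=C[C@H](C)CCC=O | intermediate
11 | (5R)-5-methylhept-6-en-1-yne | C=C[C@H](C)CCC#C | intermediate
12 | trimethyl[(5R)-5-methylhept-6-en-1-yn-1-yl]silane | C=C[C@H](C)CCC#C[Si](C)(C)C | intermediate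
13 | diethyl[(3S)-3-methyl-7-(trimethylsilyl)hept-6-yn-1-yl]borane | CCB(CC)CC[C@H](C)CCC#C[Si](C)(C)C | intermediate (not isolated)
14 | bis[(3R)-3-methyl-7-(trimethylsilyl)hept-6-yn-1-yl]zinc | [Zn](CC[C@H](C)CCC#C[Si](C)(C)C)CC[C@H](C)CCC#C[Si](C)(C)C | intermediate (not isolated)
15 | (3S,6R)-2-[(1S,2R,5R)-5,7-dimethylbicyclo[3.2.0]hept-6-en-2-yl]-6-methyl-10-(trimethylsilyl)dec-1-en-9-yn-3-ol | CC1=C[C@@]2(C)CC[C@@H](C(=C)[C@@H](O)CC[C@H](C)CCC#C[Si](C)(C)C)[C@@H]12 | intermediate
16 | (3S,6R)-2-[(1S,2R,5R)-5,7-dimethylbicyclo[3.2.0]hept-6-en-2-yl]-6-methyldec-1-en-9-yn-3-ol | CC1=C[C@@]2(C)CC[C@@H](C(=C)[C@@H](O)CC[C@H](C)CCC#C)[C@@H]12 | intermediate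
17 | (3S,6R)-2-[(1S,2R,5R)-5,7-dimethylbicyclo[3.2.0]hept-6-en-2-yl]-6-methyldec-1-en-9-yn-3-yl acetate | CC1=C[C@@]2(C)CC[C@@H](C(=C)[C@@H](OC(C)=O)CC[C@H](C)CCC#C)[C@@H]12 | intermediate
18 | tricyclic diene acetate (cyclohexa-1,3-diene b=c–d=e; exocyclic methylene and acetate as in the target) | C=C1[C@@H](OC(C)=O)CC[C@H](C)CCC2=C(C)[C@@H]3[C@H]1CC[C@]3(C)C=C2 | intermediate
19 | β-epoxide of 18 at d=e (oxirane cis to the angular methyl) | C=C1[C@@H](OC(C)=O)CC[C@H](C)CCC2=C(C)[C@@H]3[C@H]1CC[C@]3(C)[C@H]4O[C@@H]24 | intermediate
20 | CNP0192310.1 | C=C1[C@@H](OC(C)=O)CC[C@H](C)CCC2=C(C)[C@@H]3[C@H]1CC[C@]3(C)[C@@H](O)[C@@H]2O | target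

**Step count**

Total: 15 steps. Longest linear sequence: 12 steps (steps 1–6 and 10–15, from 3-methylcyclopent-2-en-1-one).

**Steps most likely to fail**

Step 13 (Proposed new method). The ring-opened alkylidene may be consumed by intermolecular ring-opening oligomerisation, or the enyne event may give the (E)-vinylcarbene or the exo regiochemistry, so that the six-membered ring cannot close.

Step 15. The vinyl epoxide may ionise to the allyl cation, which would lead to 1,4-addition of water at the methyl-bearing carbon or to loss of anti selectivity. The fallback sets out from 18 and comes back at 20. Dihydroxylation (OsO4 cat., NMO, acetone–water) of the conjugated cis double bond from the convex face should give the cis-diol F5. MnO2 (CH2Cl2) should oxidise only the allylic hydroxyl at d to give the α-hydroxy enone F6. Hydroxyl-directed reduction with Me4NBH(OAc)3 (MeCN–AcOH, −20 °C) should deliver hydride to d from the face of the hydroxyl on e and so give the trans-diol 20.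

Step 1. The chiral Lewis acid may give poor facial selectivity, or may erode the head-to-head regiochemistry of the allene addition. The fallback sets out from 1 and 2 and comes back at 3. Irradiation without Lewis acid (hν > 300 nm, CH2Cl2, −78 °C) should give the racemic ketone F1, and NaBH4 (MeOH, 0 °C) should reduce it from the convex face to the racemic endo-alcohol F2. Lipase-catalysed acylation (Burkholderia cepacia lipase, vinyl acetate) should convert the (2R) enantiomer into the acetate F3 and leave the enantiomeric alcohol, which is separated. Methanolysis (K2CO3, MeOH) should give the alcohol F4, and Dess–Martin oxidation should return enantioenriched 3.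

**Further compounds**

F1 | step 1 | racemic 5-methyl-7-methylidenebicyclo[3.2.0]heptan-2-one | C=C1C[C@@]2(C)CCC(=O)[C@@H]12.C=C1C[C@]2(C)CCC(=O)[C@H]12
F2 | step 1 | racemic endo-5-methyl-7-methylidenebicyclo[3.2.0]heptan-2-ol | C=C1C[C@@]2(C)CC[C@@H](O)[C@@H]12.C=C1C[C@]2(C)CC[C@H](O)[C@H]12
F3 | step 1 | (1S,2R,5R)-5-methyl-7-methylidenebicyclo[3.2.0]heptan-2-yl acetate | C=C1C[C@@]2(C)CC[C@@H](OC(C)=O)[C@@H]12
F4 | step 1 | (1S,2R,5R)-5-methyl-7-methylidenebicyclo[3.2.0]heptan-2-ol | C=C1C[C@@]2(C)CC[C@@H](O)[C@@H]12
F5 | step 15 | cis-diol of 18 (both hydroxyls on the face of the angular methyl) | C=C1[C@@H](OC(C)=O)CC[C@H](C)CCC2=C(C)[C@@H]3[C@H]1CC[C@]3(C)[C@@H](O)[C@H]2O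
F6 | step 15 | α-hydroxy enone (ketone at d, hydroxyl at e) | C=C1[C@@H](OC(C)=O)CC[C@H](C)CCC2=C(C)[C@@H]3[C@H]1CC[C@]3(C)[C@@H](O)C2=O
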